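**Retrosynthetic overview**

1. Target 28 ⇐ protected chalcone 27 ⇐ 8-acetyl-5,7-dihydroxychroman 22, by Claisen–Schmidt condensation at the C8 acetyl group, O7 methylation and O5 protection.
2. The plan rests on ring A (C4a, C5, C6, C7, C8, C8a): with its acetyl carbon it is an acylphloroglucinol, a folded 3,5,7-triketo ester whose C8a carbonyl is held as the O1 enol ether of the pyran ring. Hence 22 ⇐ Claisen closure C7–C8 of dihydropyran 21.
3. 21 ⇐ 6-methyldihydropyran 16 by C4a formylation, acetate aldol and oxidation (C5 to C7), then lateral acetylation of the C8 methyl group.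
4. 16 ⇐ cyclodehydration of hydroxy ketone 15 ⇐ Weinreb amide opened from the trans δ-lactone 11 ⇐ Mukaiyama–Michael addition of enol silane 9 to lactone 6. C2' comes from a Keck allylation, C4 from the trans addition, C2 from a CBS reduction.
5. Ring order: a temporary δ-lactone (closed on the C2' oxygen), then the pyran ring (O1–C8a), then ring A; the chalcone arm comes last.

Key step: step 18

Remark: chroman numbering (O1, C2, C3, C4, C4a, C5 to C8, C8a; side chain C1' to C4') is used for all intermediates. Ar = 4-(methoxymethoxy)phenyl, MOM = methoxymethyl, TBS = tert-butyldimethylsilyl. Polycarbonyl compounds are drawn as one tautomer, and 15 equilibrates with its cyclic hemiketal. The C4 descriptor is R in the TBS ethers and S in the free alcohol 28 because of a priority change only.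

**Route**

Step 1
Reactants: 1 methyl 3-(4-hydroxyphenyl)propanoate
Product: 2 methyl 3-[4-(methoxymethoxy)phenyl]propanoate
Conditions: MOMCl, iPr2NEt, CH2Cl2, 0 °C → rt
Reagents that add atoms: chloromethyl methyl ether, COCCl
Why: O-alkylation of the phenol by the chloromethyl ether (acetal protection) is fast and selective, and the aryl methoxymethyl ether tolerates the hydride, organometallic and basic steps that follow.

Step 2
Reactants: 2 methyl 3-[4-(methoxymethoxy)phenyl]propanoate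
Product: 3 3-[4-(methoxymethoxy)phenyl]propanal
Conditions: iBu2AlH (1.05 equiv), CH2Cl2, −78 °C; aq. sodium potassium tartrate
Reagents that add atoms: none
Why: Partial reduction of the ester by iBu2AlH at −78 °C stops at the aldehyde because the tetrahedral aluminium hemiacetal collapses only on work-up.

Step 3
Reactants: 3 3-[4-(methoxymethoxy)phenyl]propanal
Product: 4 (3R)-1-Ar-hex-5-en-3-ol
Conditions: (S)-BINOL (10 mol%), Ti(OiPr)4 (10 mol%), 4 Å MS, CH2Cl2; allylSnBu3, −20 °C; aq. NaHCO3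
Reagents that add atoms: allyltributylstannane, C=CC[Sn](CCCC)(CCCC)CCCC
Why: Keck asymmetric allylation, in which the (S)-BINOL–titanium Lewis acid activates the aldehyde and directs the allylstannane to its Si face, should set C2' as R under catalyst control.

Step 4
Reactants: 4 (3R)-1-Ar-hex-5-en-3-ol
Product: 5 (3R)-1-Ar-hex-5-en-3-yl prop-2-enoate
Conditions: CH2=CHCOCl, Et3N, DMAP (cat.), CH2Cl2, 0 °C
Reagents that add atoms: acryloyl chloride, C=CC(=O)Cl
Why: Acylation of the secondary alcohol by the acid chloride (esterification with DMAP catalysis) installs the second alkene for ring closure without touching the stereocentre.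

Step 5
Reactants: 5 (3R)-1-Ar-hex-5-en-3-yl prop-2-enoate
Product: 6 (6R)-6-(2-Ar-ethyl)-5,6-dihydro-2H-pyran-2-one
Conditions: second-generation Grubbs catalyst (3 mol%), CH2Cl2 (0.01 M), 40 °C
Reagents that add atoms: none
Why: Ring-closing olefin metathesis of the acrylate and the terminal alkene forms the six-membered α,β-unsaturated lactone, driven by loss of ethene, and leaves C2' unchanged.

Step 6
Reactants: 7 1-(4-hydroxyphenyl)ethanone
Product: 8 1-Ar-ethanone
Conditions: MOMCl, iPr2NEt, CH2Cl2, 0 °C → rt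
Reagents that add atoms: chloromethyl methyl ether, COCCl
Why: The same acetal protection as in step 1 masks the phenol before enol silane formation and Lewis acid chemistry.

Step 7
Reactants: 8 1-Ar-ethanone
Product: 9 (1-Ar-ethenyloxy)trimethylsilane
Conditions: TMSOTf, Et3N, CH2Cl2, 0 °C
Reagents that add atoms: trimethylsilyl trifluoromethanesulfonate, C[Si](C)(C)OS(=O)(=O)C(F)(F)F
Why: Soft enolisation of the aryl methyl ketone by silyl triflate and amine (silyl enol ether formation) gives the only possible enol silane, the nucleophile for the conjugate addition.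

Step 8
Reactants: 6 (6R)-6-(2-Ar-ethyl)-5,6-dihydro-2H-pyran-2-one; 9 (1-Ar-ethenyloxy)trimethylsilane
Product: 11 (4S,6R)-4-(2-Ar-2-oxoethyl)-6-(2-Ar-ethyl)oxan-2-one (4,6-trans), via silyl ketene acetal 10 (not isolated)
Conditions: TMSOTf (0.2 equiv), CH2Cl2, −78 → −40 °C; aq. NaHCO3
Reagents that add atoms: none
Why: In this Mukaiyama–Michael addition the silyl-activated lactone is attacked at C4 by the enol silane along an axial trajectory anti to the pseudo-equatorial C2' substituent of the half-chair, which should give the 4,6-trans adduct and so set C4 relative to C2' under substrate control, while the aryl acetals stay intact at −78 °C.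

Step 9
Reactants: 11 (4S,6R)-4-(2-Ar-2-oxoethyl)-6-(2-Ar-ethyl)oxan-2-one
Product: 12 (3S,5R)-7-Ar-3-(2-Ar-2-oxoethyl)-5-hydroxy-N-methoxy-N-methylheptanamide
Conditions: MeNH(OMe)·HCl, AlMe3, CH2Cl2, 0 °C → rt; aq. sodium potassium tartrate
Reagents that add atoms: N,O-dimethylhydroxylamine hydrochloride, CNOC.Cl
Why: Aminolysis of the lactone by the aluminium amide (Weinreb amide formation) opens the temporary ring, frees the C2' hydroxyl for protection and turns C8a into an acyl group that accepts exactly one carbon nucleophile.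

Step 10
Reactants: 12 (3S,5R)-7-Ar-3-(2-Ar-2-oxoethyl)-5-hydroxy-N-methoxy-N-methylheptanamide
Product: 13 (3S,5R)-7-Ar-3-(2-Ar-2-oxoethyl)-5-(TBS-oxy)-N-methoxy-N-methylheptanamide
Conditions: TBSCl, imidazole, DMF, rt
Reagents that add atoms: tert-butyldimethylsilyl chloride, CC(C)(C)[Si](C)(C)Cl
Why: Silylation of the secondary alcohol (any hemiketal with the aryl ketone drains through the open form) blocks relactonisation and ensures that later only the C2 oxygen can close the pyran ring.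

Step 11
Reactants: 13 (3S,5R)-7-Ar-3-(2-Ar-2-oxoethyl)-5-(TBS-oxy)-N-methoxy-N-methylheptanamide
Product: 14 (3R,5R)-7-Ar-3-[(2R)-2-Ar-2-hydroxyethyl]-5-(TBS-oxy)-N-methoxy-N-methylheptanamide
Conditions: (S)-2-methyl-CBS-oxazaborolidine (0.2 equiv), BH3·SMe2, THF, −20 °C; MeOH
Reagents that add atoms: none
Why: Corey–Bakshi–Shibata reduction of the aryl ketone, with the aryl ring as the large group, should give the (R)-carbinol at C2 under reagent control, while the Weinreb amide, the silyl ether and the acetals are inert to the borane at −20 °C.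

Step 12
Reactants: 14 (3R,5R)-7-Ar-3-[(2R)-2-Ar-2-hydroxyethyl]-5-(TBS-oxy)-N-methoxy-N-methylheptanamide
Product: 15 (4R,6R)-8-Ar-4-[(2R)-2-Ar-2-hydroxyethyl]-6-(TBS-oxy)octan-2-one
Conditions: MeMgBr (3.5 equiv), THF, 0 °C; aq. NH4Cl
Reagents that add atoms: methylmagnesium bromide, C[Mg]Br
Why: In this Weinreb ketone synthesis the chelated tetrahedral magnesium adduct survives until work-up, so a single methyl group (the future C8) is added to C8a and the benzylic alkoxide is a spectator.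

Step 13
Reactants: 15 (4R,6R)-8-Ar-4-[(2R)-2-Ar-2-hydroxyethyl]-6-(TBS-oxy)octan-2-one
Product: 16 (2R,4R)-2-Ar-4-[(2R)-4-Ar-2-(TBS-oxy)butyl]-6-methyl-3,4-dihydro-2H-pyran (2,4-trans)
Conditions: PPTS (0.1 equiv), 4 Å MS, PhMe, 80 °C
Reagents that add atoms: none
Why: Acid-catalysed cyclodehydration, by hemiketal formation between the C2 hydroxyl and the C8a ketone and loss of water through the oxocarbenium ion, should give the more substituted endocyclic enol ether, and since the C2–O bond is never broken C2 keeps its configuration and the ring is 2,4-trans.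

Step 14
Reactants: 16 (2R,4R)-2-Ar-4-[(2R)-4-Ar-2-(TBS-oxy)butyl]-6-methyl-3,4-dihydro-2H-pyran
Product: 18 (2R,4R)-2-Ar-4-[(2R)-4-Ar-2-(TBS-oxy)butyl]-6-methyl-3,4-dihydro-2H-pyran-5-carbaldehyde, via iminium chloride 17 (not isolated)
Conditions: POCl3, DMF, CH2Cl2, 0 °C → rt; aq. NaOAc
Reagents that add atoms: N,N-dimethylformamide, CN(C)C=O; water, O
Why: In this Vilsmeier–Haack formylation the chloroiminium ion attacks the nucleophilic β-carbon C4a of the enol ether, proton loss restores the C4a=C8a bond and hydrolysis gives the β-alkoxy enal, as in the C2-formylation of glycals.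

Step 15
Reactants: 18 (2R,4R)-2-Ar-4-[(2R)-4-Ar-2-(TBS-oxy)butyl]-6-methyl-3,4-dihydro-2H-pyran-5-carbaldehyde
Product: 19 methyl 3-{(2R,4R)-2-Ar-4-[(2R)-4-Ar-2-(TBS-oxy)butyl]-6-methyl-3,4-dihydro-2H-pyran-5-yl}-3-hydroxypropanoate (both carbinol epimers)
Conditions: LiN(iPr)2, MeOAc, THF, −78 °C; then 18; aq. NH4Cl, 0 °C
Reagents that add atoms: methyl acetate, CC(=O)OC
Why: Aldol addition of the lithium enolate of methyl acetate to the aldehyde carbon attaches C6 and C7, and the new carbinol centre is of no consequence because it is oxidised in the next step.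

Step 16
Reactants: 19 methyl 3-{(2R,4R)-2-Ar-4-[(2R)-4-Ar-2-(TBS-oxy)butyl]-6-methyl-3,4-dihydro-2H-pyran-5-yl}-3-hydroxypropanoate
Product: 20 methyl 3-{(2R,4R)-2-Ar-4-[(2R)-4-Ar-2-(TBS-oxy)butyl]-6-methyl-3,4-dihydro-2H-pyran-5-yl}-3-oxopropanoate
Conditions: Dess–Martin periodinane (1.2 equiv), NaHCO3, CH2Cl2, 0 °C → rt
Reagents that add atoms: none
Why: Dess–Martin oxidation of the allylic secondary alcohol under bicarbonate buffer gives the β-keto ester without exposing the acid-sensitive enol ether to acid.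

Step 17
Reactants: 20 methyl 3-{(2R,4R)-2-Ar-4-[(2R)-4-Ar-2-(TBS-oxy)butyl]-6-methyl-3,4-dihydro-2H-pyran-5-yl}-3-oxopropanoate
Product: 21 methyl 3-{(2R,4R)-2-Ar-4-[(2R)-4-Ar-2-(TBS-oxy)butyl]-6-(2-oxopropyl)-3,4-dihydro-2H-pyran-5-yl}-3-oxopropanoate
Conditions: LiN(iPr)2 (2.3 equiv), THF, −78 → −30 °C; MeC(O)N(OMe)Me, −78 → 0 °C; AcOH
Reagents that add atoms: N-methoxy-N-methylacetamide, CC(=O)N(C)OC
Why: In this lateral (vinylogous) Claisen acylation the first equivalent of base forms the keto ester enolate and the second removes a proton from the C8 methyl group, whose anion is conjugated through C8a=C4a to the C5 carbonyl, and this more reactive terminus adds to the Weinreb amide, which releases the ketone only on quench, as known for the dianions of β-keto esters and of 4-hydroxy-6-methylpyran-2-one.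

Step 18
Reactants: 21 methyl 3-{(2R,4R)-2-Ar-4-[(2R)-4-Ar-2-(TBS-oxy)butyl]-6-(2-oxopropyl)-3,4-dihydro-2H-pyran-5-yl}-3-oxopropanoate
Product: 22 1-{(2R,4R)-2-Ar-4-[(2R)-4-Ar-2-(TBS-oxy)butyl]-5,7-dihydroxy-3,4-dihydro-2H-chromen-8-yl}ethanone
Conditions: Mg(OMe)2 (8 equiv), MeOH, reflux; cold 0.5 M HCl
Reagents that add atoms: none
Why: Mg(OMe)2 converts 21 into its magnesium-chelated polyenolate, in which C8, flanked by the acetyl carbonyl and the C8a=C4a enol ether, attacks the C7 ester carbonyl; loss of methoxide and two enolisations then give the aromatic ring A. This is a Claisen (Dieckmann-type) cyclisation, the mode by which 3,5,7-triketo esters are known to give acylphloroglucinols with magnesium methoxide. Ring A is closed by a 6-exo-trig attack that forms C7–C8, and the cis C4a=C8a bond inside the pyran ring already holds C8 and the keto ester arm on the same side, so the chain needs no folding. No stereocentre is formed, and C2, C4 and C2' carry no acidic hydrogen under these conditions and stay untouched. The step needs Claisen closure (C8 onto C7) and not aldol closure (C6 onto the acetyl carbonyl): expulsion of methoxide followed by aromatisation to a magnesium phenoxide is irreversible, whereas the aldol adduct is a hindered tertiary alkoxide that can revert, so hot methanolic Mg(OMe)2 should funnel the equilibrating enolates to the acylphloroglucinol. O1 is fixed beforehand next to the acyl-bearing carbon, so no choice between phenolic oxygens arises, and only O7–H ends up chelated to the acetyl group.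

Step 19
Reactants: 22 1-{(2R,4R)-2-Ar-4-[(2R)-4-Ar-2-(TBS-oxy)butyl]-5,7-dihydroxy-3,4-dihydro-2H-chromen-8-yl}ethanone
Product: 23 1-{(2R,4R)-2-Ar-4-[(2R)-4-Ar-2-(TBS-oxy)butyl]-7-hydroxy-5-(methoxymethoxy)-3,4-dihydro-2H-chromen-8-yl}ethanone
Conditions: MOMCl (1.1 equiv), iPr2NEt, CH2Cl2, 0 °C
Reagents that add atoms: chloromethyl methyl ether, COCCl
Why: Acetal protection under mild base selects the free O5–H because O7–H is tied up in a hydrogen bond to the acetyl carbonyl and is far less nucleophilic.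

Step 20
Reactants: 23 1-{(2R,4R)-2-Ar-4-[(2R)-4-Ar-2-(TBS-oxy)butyl]-7-hydroxy-5-(methoxymethoxy)-3,4-dihydro-2H-chromen-8-yl}ethanone
Product: 24 1-{(2R,4R)-2-Ar-4-[(2R)-4-Ar-2-(TBS-oxy)butyl]-7-methoxy-5-(methoxymethoxy)-3,4-dihydro-2H-chromen-8-yl}ethanone
Conditions: MeI, K2CO3, acetone, reflux
Reagents that add atoms: iodomethane, CI
Why: Williamson methylation under forcing carbonate conditions alkylates the remaining chelated O7–H, the only free hydroxyl left.

Step 21
Reactants: 25 4-hydroxybenzaldehyde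
Product: 26 4-(methoxymethoxy)benzaldehyde
Conditions: MOMCl, iPr2NEt, CH2Cl2, 0 °C → rt
Reagents that add atoms: chloromethyl methyl ether, COCCl
Why: The same acetal protection as in step 1 keeps the aldehyde from being deactivated as a phenoxide in the base-mediated condensation.

Step 22
Reactants: 24 1-{(2R,4R)-2-Ar-4-[(2R)-4-Ar-2-(TBS-oxy)butyl]-7-methoxy-5-(methoxymethoxy)-3,4-dihydro-2H-chromen-8-yl}ethanone; 26 4-(methoxymethoxy)benzaldehyde
Product: 27 (2E)-3-Ar-1-{(2R,4R)-2-Ar-4-[(2R)-4-Ar-2-(TBS-oxy)butyl]-7-methoxy-5-(methoxymethoxy)-3,4-dihydro-2H-chromen-8-yl}prop-2-en-1-one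
Conditions: KOH, EtOH/H2O, rt
Reagents that add atoms: none
Why: Claisen–Schmidt condensation (crossed aldol addition of the methyl ketone enolate to the non-enolisable aldehyde, then E1cB dehydration) should give the (E)-enone, and with O7 methylated no ortho hydroxyl is left that could cyclise to a flavanone.

Step 23
Reactants: 27 (2E)-3-Ar-1-{(2R,4R)-2-Ar-4-[(2R)-4-Ar-2-(TBS-oxy)butyl]-7-methoxy-5-(methoxymethoxy)-3,4-dihydro-2H-chromen-8-yl}prop-2-en-1-one
Product: 28 (2E)-1-{(2R,4S)-5-hydroxy-4-[(2R)-2-hydroxy-4-(4-hydroxyphenyl)butyl]-2-(4-hydroxyphenyl)-7-methoxy-3,4-dihydro-2H-chromen-8-yl}-3-(4-hydroxyphenyl)prop-2-en-1-one (CNP0102599.2)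
Conditions: HCl (2 M), MeOH/THF, rt
Reagents that add atoms: none
Why: Acid-catalysed acetal exchange with methanol removes the four methoxymethyl groups and solvolyses the silyl ether in one operation (global deprotection), run at room temperature to keep the benzylic C2–O1 bond from ionising.

**Compound list**

1 | methyl 3-(4-hydroxyphenyl)propanoate | COC(=O)CCc1ccc(O)cc1 | starting material
2 | methyl 3-[4-(methoxymethoxy)phenyl]propanoate | COCOc1ccc(CCC(=O)OC)cc1 | intermediate
3 | 3-[4-(methoxymethoxy)phenyl]propanal | COCOc1ccc(CCC=O)cc1 | intermediate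
4 | (3R)-1-[4-(methoxymethoxy)phenyl]hex-5-en-3-ol | C=CC[C@H](O)CCc1ccc(OCOC)cc1 | intermediate
5 | (3R)-1-[4-(methoxymethoxy)phenyl]hex-5-en-3-yl prop-2-enoate | C=CC[C@H](OC(=O)C=C)CCc1ccc(OCOC)cc1 | intermediate
6 | (6R)-6-{2-[4-(methoxymethoxy)phenyl]ethyl}-5,6-dihydro-2H-pyran-2-one | O=C1C=CC[C@@H](CCc2ccc(OCOC)cc2)O1 | intermediate
7 | 1-(4-hydroxyphenyl)ethanone | CC(=O)c1ccc(O)cc1 | starting material
8 | 1-[4-(methoxymethoxy)phenyl]ethanone | CC(=O)c1ccc(OCOC)cc1 | intermediate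
9 | ({1-[4-(methoxymethoxy)phenyl]ethenyl}oxy)trimethylsilane | C=C(O[Si](C)(C)C)c1ccc(OCOC)cc1 | intermediate
10 | (2R,4S)-4-(2-Ar-2-oxoethyl)-2-(2-Ar-ethyl)-6-(trimethylsilyloxy)-3,4-dihydro-2H-pyran (silyl ketene acetal of 11) | C[Si](C)(C)OC1=C[C@H](CC(=O)c2ccc(OCOC)cc2)C[C@@H](CCc2ccc(OCOC)cc2)O1 | intermediate (not isolated)
11 | (4S,6R)-4-(2-Ar-2-oxoethyl)-6-(2-Ar-ethyl)oxan-2-one (4,6-trans) | O=C1C[C@H](CC(=O)c2ccc(OCOC)cc2)C[C@@H](CCc2ccc(OCOC)cc2)O1 | intermediate
12 | (3S,5R)-7-Ar-3-(2-Ar-2-oxoethyl)-5-hydroxy-N-methoxy-N-methylheptanamide | CON(C)C(=O)C[C@H](CC(=O)c1ccc(OCOC)cc1)C[C@H](O)CCc1ccc(OCOC)cc1 | intermediate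
13 | (3S,5R)-7-Ar-3-(2-Ar-2-oxoethyl)-5-(TBS-oxy)-N-methoxy-N-methylheptanamide | CON(C)C(=O)C[C@H](CC(=O)c1ccc(OCOC)cc1)C[C@H](O[Si](C)(C)C(C)(C)C)CCc1ccc(OCOC)cc1 | intermediate
14 | (3R,5R)-7-Ar-3-[(2R)-2-Ar-2-hydroxyethyl]-5-(TBS-oxy)-N-methoxy-N-methylheptanamide | CON(C)C(=O)C[C@H](C[C@@H](O)c1ccc(OCOC)cc1)C[C@H](O[Si](C)(C)C(C)(C)C)CCc1ccc(OCOC)cc1 | intermediate
15 | (4R,6R)-8-Ar-4-[(2R)-2-Ar-2-hydroxyethyl]-6-(TBS-oxy)octan-2-one | CC(=O)C[C@H](C[C@@H](O)c1ccc(OCOC)cc1)C[C@H](O[Si](C)(C)C(C)(C)C)CCc1ccc(OCOC)cc1 | intermediate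
16 | (2R,4R)-2-Ar-4-[(2R)-4-Ar-2-(TBS-oxy)butyl]-6-methyl-3,4-dihydro-2H-pyran (2,4-trans) | CC1=C[C@@H](C[C@H](O[Si](C)(C)C(C)(C)C)CCc2ccc(OCOC)cc2)C[C@H](c2ccc(OCOC)cc2)O1 | intermediate
17 | N,N-dimethyliminium chloride of aldehyde 18 | CC1=C(C=[N+](C)C)[C@@H](C[C@H](O[Si](C)(C)C(C)(C)C)CCc2ccc(OCOC)cc2)C[C@H](c2ccc(OCOC)cc2)O1.[Cl-] | intermediate (not isolated)
18 | (2R,4R)-2-Ar-4-[(2R)-4-Ar-2-(TBS-oxy)butyl]-6-methyl-3,4-dihydro-2H-pyran-5-carbaldehyde | CC1=C(C=O)[C@@H](C[C@H](O[Si](C)(C)C(C)(C)C)CCc2ccc(OCOC)cc2)C[C@H](c2ccc(OCOC)cc2)O1 | intermediate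
19 | methyl 3-{(2R,4R)-2-Ar-4-[(2R)-4-Ar-2-(TBS-oxy)butyl]-6-methyl-3,4-dihydro-2H-pyran-5-yl}-3-hydroxypropanoate (both carbinol epimers) | COC(=O)CC(O)C1=C(C)O[C@@H](c2ccc(OCOC)cc2)C[C@@H]1C[C@H](O[Si](C)(C)C(C)(C)C)CCc2ccc(OCOC)cc2 | intermediate
20 | methyl 3-{(2R,4R)-2-Ar-4-[(2R)-4-Ar-2-(TBS-oxy)butyl]-6-methyl-3,4-dihydro-2H-pyran-5-yl}-3-oxopropanoate | COC(=O)CC(=O)C1=C(C)O[C@@H](c2ccc(OCOC)cc2)C[C@@H]1C[C@H](O[Si](C)(C)C(C)(C)C)CCc2ccc(OCOC)cc2 | intermediate
21 | methyl 3-{(2R,4R)-2-Ar-4-[(2R)-4-Ar-2-(TBS-oxy)butyl]-6-(2-oxopropyl)-3,4-dihydro-2H-pyran-5-yl}-3-oxopropanoate | COC(=O)CC(=O)C1=C(CC(C)=O)O[C@@H](c2ccc(OCOC)cc2)C[C@@H]1C[C@H](O[Si](C)(C)C(C)(C)C)CCc2ccc(OCOC)cc2 | intermediate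
22 | 1-{(2R,4R)-2-Ar-4-[(2R)-4-Ar-2-(TBS-oxy)butyl]-5,7-dihydroxy-3,4-dihydro-2H-chromen-8-yl}ethanone | CC(=O)c1c(O)cc(O)c2c1O[C@@H](c1ccc(OCOC)cc1)C[C@@H]2C[C@H](O[Si](C)(C)C(C)(C)C)CCc1ccc(OCOC)cc1 | intermediate
23 | 1-{(2R,4R)-2-Ar-4-[(2R)-4-Ar-2-(TBS-oxy)butyl]-7-hydroxy-5-(methoxymethoxy)-3,4-dihydro-2H-chromen-8-yl}ethanone | CC(=O)c1c(O)cc(OCOC)c2c1O[C@@H](c1ccc(OCOC)cc1)C[C@@H]2C[C@H](O[Si](C)(C)C(C)(C)C)CCc1ccc(OCOC)cc1 | intermediate
24 | 1-{(2R,4R)-2-Ar-4-[(2R)-4-Ar-2-(TBS-oxy)butyl]-7-methoxy-5-(methoxymethoxy)-3,4-dihydro-2H-chromen-8-yl}ethanone | COc1cc(OCOC)c2c(c1C(C)=O)O[C@@H](c1ccc(OCOC)cc1)C[C@@H]2C[C@H](O[Si](C)(C)C(C)(C)C)CCc1ccc(OCOC)cc1 | intermediate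
25 | 4-hydroxybenzaldehyde | O=Cc1ccc(O)cc1 | starting material
26 | 4-(methoxymethoxy)benzaldehyde | COCOc1ccc(C=O)cc1 | intermediate
27 | (2E)-3-Ar-1-{(2R,4R)-2-Ar-4-[(2R)-4-Ar-2-(TBS-oxy)butyl]-7-methoxy-5-(methoxymethoxy)-3,4-dihydro-2H-chromen-8-yl}prop-2-en-1-one | COc1cc(OCOC)c2c(c1C(=O)/C=C/c1ccc(OCOC)cc1)O[C@@H](c1ccc(OCOC)cc1)C[C@@H]2C[C@H](O[Si](C)(C)C(C)(C)C)CCc1ccc(OCOC)cc1 | intermediate
28 | (2E)-1-{(2R,4S)-5-hydroxy-4-[(2R)-2-hydroxy-4-(4-hydroxyphenyl)butyl]-2-(4-hydroxyphenyl)-7-methoxy-3,4-dihydro-2H-chromen-8-yl}-3-(4-hydroxyphenyl)prop-2-en-1-one | COc1cc(O)c2c(c1C(=O)/C=C/c1ccc(O)cc1)O[C@@H](c1ccc(O)cc1)C[C@@H]2C[C@H](O)CCc1ccc(O)cc1 | target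

**Step count and risks**

Total steps: 23. Longest linear sequence: 20 (steps 1 to 5, 8 to 20, 22, 23).

Steps most likely to fail:

1. Step 17 (lateral acetylation of the dianion). What may go wrong: the strongly basic dianion may deprotonate the amide methyl group instead of adding to it, or acyl transfer may fall on oxygen, so that 20 is returned or enol esters form. Fallback, from 20 back to 21: the same dianion is trapped at −78 °C by acetaldehyde, which adds at carbon much faster than it is enolised, to give the 2-hydroxypropyl compound F1. Dess–Martin oxidation of its secondary alcohol (NaHCO3, CH2Cl2, 0 °C) then gives 21. The acyl transfer is thus replaced by an aldol addition and an oxidation.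

2. Step 18 (key Claisen cyclisation). What may go wrong: ring closure through the other pair of carbons (attack of C6 on the acetyl carbonyl, then dehydration), or methoxide-induced loss of the acetyl group before closure. Fallback, from 20 to 23: O-alkylation of the keto ester enolate (NaH, MOMCl, THF/DMPU) gives the (E)-enol methoxymethyl ether F2, in which C6 is no longer a nucleophile. A single deprotonation of the C8 methyl group (LiN(iPr)2, THF, −78 °C) and N-methoxy-N-methylacetamide give the acetonyl enol ether F3. NaOMe in MeOH (50 °C) then closes ring A by the same C8-to-C7 acyl substitution with loss of methanol. This delivers 23 directly with the O5 acetal already in place, so steps 18 and 19 are both replaced.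

3. Step 23 (global deprotection). What may go wrong: acid-induced ionisation of the benzylic C2–O1 bond (the leaving group is an acyl-substituted phenol and the cation is stabilised by the 4-oxygenated aryl ring), with epimerisation at C2 or methanolysis of the pyran ring. Fallback, from 27 to 28: TMSOTf and 2,2'-bipyridyl (CH3CN, 0 °C) convert the four aryl acetals into aryl trimethylsilyl ethers without free Brønsted acid, and water releases the silyl-protected tetraphenol F4. HF·pyridine buffered with pyridine (THF, 0 °C) then removes the silyl ether and gives 28.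

Further compounds
F1 | step 17 | methyl 3-{(2R,4R)-2-Ar-4-[(2R)-4-Ar-2-(TBS-oxy)butyl]-6-(2-hydroxypropyl)-3,4-dihydro-2H-pyran-5-yl}-3-oxopropanoate (both carbinol epimers) | COC(=O)CC(=O)C1=C(CC(C)O)O[C@@H](c2ccc(OCOC)cc2)C[C@@H]1C[C@H](O[Si](C)(C)C(C)(C)C)CCc2ccc(OCOC)cc2
F2 | step 18 | methyl (2E)-3-{(2R,4R)-2-Ar-4-[(2R)-4-Ar-2-(TBS-oxy)butyl]-6-methyl-3,4-dihydro-2H-pyran-5-yl}-3-(methoxymethoxy)prop-2-enoate | COC(=O)/C=C(/OCOC)C1=C(C)O[C@@H](c2ccc(OCOC)cc2)C[C@@H]1C[C@H](O[Si](C)(C)C(C)(C)C)CCc2ccc(OCOC)cc2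
F3 | step 18 | methyl (2E)-3-{(2R,4R)-2-Ar-4-[(2R)-4-Ar-2-(TBS-oxy)butyl]-6-(2-oxopropyl)-3,4-dihydro-2H-pyran-5-yl}-3-(methoxymethoxy)prop-2-enoate | COC(=O)/C=C(/OCOC)C1=C(CC(C)=O)O[C@@H](c2ccc(OCOC)cc2)C[C@@H]1C[C@H](O[Si](C)(C)C(C)(C)C)CCc2ccc(OCOC)cc2
F4 | step 23 | (2E)-1-{(2R,4R)-5-hydroxy-2-(4-hydroxyphenyl)-4-[(2R)-4-(4-hydroxyphenyl)-2-(TBS-oxy)butyl]-7-methoxy-3,4-dihydro-2H-chromen-8-yl}-3-(4-hydroxyphenyl)prop-2-en-1-one | COc1cc(O)c2c(c1C(=O)/C=C/c1ccc(O)cc1)O[C@@H](c1ccc(O)cc1)C[C@@H]2C[C@H](O[Si](C)(C)C(C)(C)C)CCc1ccc(O)cc1
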